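**Plan**

1. Retrosynthetic cuts, in order: (a) the ten O–benzyl bonds and a blocking C8(D)–Br bond; (b) C3–O and C4–H of ring C (syn hydroboration of a flav-3-ene); (c) O1–C2, which opens ring C to a triaryl allylic carbinol; (d) the interflavan bond C4–C6(D), as aryl-metal plus chalcone carbonyl; (e) the chalcone C=C (aldol).
2. Forward: (+)-gallocatechin supplies rings D, E and F intact. It is benzylated, brominated at C8(D), iodinated at C6(D), metalated there and added to a 2′-hydroxychalcone that carries rings A and B. Ring C is then closed at O1–C2, its C3=C4 bond is hydrated syn with oxygen at C3, and hydrogenolysis finishes.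
3. Stereochemistry: C2 and C3 of the lower unit come from the chiral pool. C2 of the upper unit is set in the ring closure by a chiral Brønsted acid (chiral ion pair). C3 and C4 are relayed from C2 by syn addition of H–B opposite to ring B. The 4→6 regiochemistry is fixed by halogen placement.
4. Enabling feature: C4 is flanked by ring A, whose ortho oxygen is O1, and by the trioxygenated ring D, and it is allylic to C2, which carries ring B. A C4 carbinol therefore ionizes very easily to a triaryl allyl cation (an O-protonated o-quinone allide of ring A) whose far terminus C2 lies within reach of O1.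

Key step: step 7

Remark on labels: the upper (robinetinidol) unit has rings A, B, C and atoms O1, C2, C3, C4; the lower (gallocatechin) unit has rings D, E, F, and its positions are written C6(D), C8(D). "BGC" stands for the (2R,3S)-3,5,7-tris(benzyloxy)-8-bromo-2-[3,4,5-tris(benzyloxy)phenyl]chroman-6-yl group.

Remark on the chemistry: the enantiomer of the chiral acid of step 7 is chosen to deliver the (2S)-chromene.

**Route**

Step 1
Reactants: 1 (+)-gallocatechin
Product: 2 5,7,3′,4′,5′-penta-O-benzyl-(+)-gallocatechin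
Conditions: BnBr (5.5 equiv), K2CO3, DMF, argon, 0 °C → rt
Reagents that add atoms: benzyl bromide, BrCc1ccccc1
Why: Williamson etherification in which K2CO3 deprotonates only the five phenols and not the C3 alcohol, and O-alkylation under argon at low temperature should outrun oxidation of the pyrogallol ring; no stereocenter is touched.

Step 2
Reactants: 2 5,7,3′,4′,5′-penta-O-benzyl-(+)-gallocatechin
Product: 3 3,5,7,3′,4′,5′-hexa-O-benzyl-(+)-gallocatechin
Conditions: NaH, BnBr, Bu4NI (cat.), THF/DMF, 0 °C → rt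
Reagents that add atoms: benzyl bromide, BrCc1ccccc1
Why: Williamson etherification of the secondary C3 alkoxide, the usual way to cap the 3-OH of benzylated flavan-3-ols; the configuration at C3 is retained because only the O–H bond reacts.

Step 3
Reactants: 3 3,5,7,3′,4′,5′-hexa-O-benzyl-(+)-gallocatechin
Product: 4 8-bromo-3,5,7,3′,4′,5′-hexa-O-benzyl-(+)-gallocatechin
Conditions: N-bromosuccinimide (1.0 equiv), CH2Cl2, −78 °C → rt, dark
Reagents that add atoms: N-bromosuccinimide, O=C1CCC(=O)N1Br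
Why: Electrophilic aromatic bromination should go to C8(D), the more accessible of the two free positions of the phloroglucinol-type ring D, as is the rule for benzylated catechins; the bromine then blocks C8(D).

Step 4
Reactants: 4 8-bromo-3,5,7,3′,4′,5′-hexa-O-benzyl-(+)-gallocatechin
Product: 5 8-bromo-6-iodo-3,5,7,3′,4′,5′-hexa-O-benzyl-(+)-gallocatechin
Conditions: N-iodosuccinimide (1.2 equiv), CF3CO2H (cat.), MeCN/CH2Cl2, 0 °C → rt
Reagents that add atoms: N-iodosuccinimide, O=C1CCC(=O)N1I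
Why: Electrophilic aromatic iodination at C6(D), the only free position left on the trioxygenated ring D, which is far more electron-rich than ring E or the benzyl groups.

Step 5
Reactants: 6 1-[4-(benzyloxy)-2-hydroxyphenyl]ethanone; 7 3,4,5-tris(benzyloxy)benzaldehyde
Product: 8 (E)-1-[4-(benzyloxy)-2-hydroxyphenyl]-3-[3,4,5-tris(benzyloxy)phenyl]prop-2-en-1-one
Conditions: KOH (aq. 50 %), EtOH, rt; then dilute HCl to pH 5
Reagents that add atoms: none
Why: Claisen–Schmidt (crossed aldol) condensation with a non-enolizable aldehyde; E1cB dehydration should give the conjugated E-enone.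

Step 6
Reactants: 5 8-bromo-6-iodo-3,5,7,3′,4′,5′-hexa-O-benzyl-(+)-gallocatechin; 8 (E)-1-[4-(benzyloxy)-2-hydroxyphenyl]-3-[3,4,5-tris(benzyloxy)phenyl]prop-2-en-1-one
Product: 12 (E)-1-[4-(benzyloxy)-2-hydroxyphenyl]-1-BGC-3-[3,4,5-tris(benzyloxy)phenyl]prop-2-en-1-ol (both carbinol epimers), via chalcone lithium phenoxide 9 (not isolated), via aryllithium 10 (not isolated), via arylcerium dichloride 11 (not isolated)
Conditions: 5, n-BuLi (1.05 equiv), THF, −78 °C; CeCl3 (anhydrous, 1.2 equiv), −78 °C; then 9 [from 8 and LiN(SiMe3)2, THF, −78 °C], −78 → −30 °C; aq. NH4Cl/NH3 (pH 9); basic alumina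
Reagents that add atoms: none
Why: Iodine–lithium exchange is much faster than bromine–lithium exchange at −78 °C, so only C6(D) is metalated, and the organocerium reagent should add 1,2 to the enone carbonyl of the pre-formed phenoxide instead of 1,4 or acting as a base; the new carbinol center forms without control and is erased in step 7.

Step 7
Reactants: 12 (E)-1-[4-(benzyloxy)-2-hydroxyphenyl]-1-BGC-3-[3,4,5-tris(benzyloxy)phenyl]prop-2-en-1-ol
Product: 14 (2S)-7-(benzyloxy)-4-BGC-2-[3,4,5-tris(benzyloxy)phenyl]-2H-chromene, via triaryl allyl cation 13 (not isolated)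
Conditions: 3,3′-bis(2,4,6-triisopropylphenyl)-1,1′-binaphthyl-2,2′-diyl N-triflylphosphoramide (5 mol %, using the enantiomer that gives (2S)-14), toluene, −78 °C, dark; Et3N quench at −78 °C
Reagents that add atoms: none
Why: The strong chiral acid protonates the tertiary, doubly benzylic and allylic C4 hydroxyl, water leaves, and the 1,1,3-triaryl allyl cation 13 (an O-protonated o-quinone allide of ring A) stays ion-paired with the chiral phosphoramidate and hydrogen-bonded to it through the ring A phenol; the phenol oxygen O1 then attacks the far allyl terminus C2 and the anion takes up the proton. The closest known reaction type is the chiral N-triflylphosphoramide-catalysed intramolecular allylic substitution of o-hydroxyaryl allylic alcohols to 2-aryl-2H-chromenes through chiral contact ion pairs. Ring C closes in a 6-endo-trig mode, which from the neutral quinone allide is a thermally allowed oxa-6π electrocyclization. The single new stereocenter C2 is controlled by the chiral counter-anion, which covers one face of the planar terminus, while the gallocatechin stereocenters are too remote to interfere and the unselective C4 center of 12 vanishes on ionization. The step needs closure by O1 and no reopening of the product: the free ortho phenol is the only nucleophile that gives a neutral six-membered product, both ortho positions of ring D are substituted so that ring cannot close an indene, and low temperature with an amine quench should keep the benzylic, allylic C2–O1 bond from re-ionizing.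

Step 8
Reactants: 14 (2S)-7-(benzyloxy)-4-BGC-2-[3,4,5-tris(benzyloxy)phenyl]-2H-chromene
Product: 16 (2R,3S,4S)-7-(benzyloxy)-4-BGC-2-[3,4,5-tris(benzyloxy)phenyl]chroman-3-ol, via C3 alkylborane 15 (not isolated)
Conditions: BH3·THF (excess), THF, 0 °C → rt; then NaOH (aq.), H2O2, 0 °C
Reagents that add atoms: hydrogen peroxide, OO; borane–tetrahydrofuran, B.C1CCOC1 (its boron stays only in 15)
Why: Hydroboration–oxidation, in which BH3 adds syn across the styrenic C3=C4 bond with boron at the less substituted C3 and hydrogen at C4, from the face opposite ring B at C2, and oxidation with retention should give the 2,3-trans-3,4-trans arrangement (3S,4S) with rings B and D cis.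

Step 9
Reactants: 16 (2R,3S,4S)-7-(benzyloxy)-4-BGC-2-[3,4,5-tris(benzyloxy)phenyl]chroman-3-ol
Product: 17 robinetinidol-(4α→6)-gallocatechin (CNP0311915.1)
Conditions: H2 (1 atm), Pd(OH)2/C, Et3N, THF/MeOH/H2O, rt; Sephadex LH-20
Reagents that add atoms: none
Why: Hydrogenolysis over Pd(OH)2/C should cleave all ten benzyl ethers and, with Et3N as scavenger of HBr, the aryl C–Br bond at C8(D), as is usual for bromine-blocked proanthocyanidin precursors; no stereocenter is touched and the interflavan C–C bond is not hydrogenolysed.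

**Compound list**

1 | (+)-gallocatechin, (2R,3S)-2-(3,4,5-trihydroxyphenyl)chromane-3,5,7-triol | c1c(O)cc2c(c1O)C[C@H](O)[C@@H](c3cc(O)c(O)c(O)c3)O2 | starting material

2 | 5,7,3′,4′,5′-penta-O-benzyl-(+)-gallocatechin | c1c(OCc4ccccc4)cc2c(c1OCc4ccccc4)C[C@H](O)[C@@H](c3cc(OCc4ccccc4)c(OCc4ccccc4)c(OCc4ccccc4)c3)O2 | intermediate

3 | 3,5,7,3′,4′,5′-hexa-O-benzyl-(+)-gallocatechin | c1c(OCc4ccccc4)cc2c(c1OCc4ccccc4)C[C@H](OCc4ccccc4)[C@@H](c3cc(OCc4ccccc4)c(OCc4ccccc4)c(OCc4ccccc4)c3)O2 | intermediate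

4 | 8-bromo-3,5,7,3′,4′,5′-hexa-O-benzyl-(+)-gallocatechin | c1c(OCc4ccccc4)c(Br)c2c(c1OCc4ccccc4)C[C@H](OCc4ccccc4)[C@@H](c3cc(OCc4ccccc4)c(OCc4ccccc4)c(OCc4ccccc4)c3)O2 | intermediate

5 | 8-bromo-6-iodo-3,5,7,3′,4′,5′-hexa-O-benzyl-(+)-gallocatechin | Ic1c(OCc4ccccc4)c(Br)c2c(c1OCc4ccccc4)C[C@H](OCc4ccccc4)[C@@H](c3cc(OCc4ccccc4)c(OCc4ccccc4)c(OCc4ccccc4)c3)O2 | intermediate

6 | 1-[4-(benzyloxy)-2-hydroxyphenyl]ethanone | CC(=O)c1ccc(OCc2ccccc2)cc1O | starting material

7 | 3,4,5-tris(benzyloxy)benzaldehyde | O=Cc1cc(OCc2ccccc2)c(OCc2ccccc2)c(OCc2ccccc2)c1 | starting material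

8 | (E)-1-[4-(benzyloxy)-2-hydroxyphenyl]-3-[3,4,5-tris(benzyloxy)phenyl]prop-2-en-1-one | O=C(/C=C/c1cc(OCc2ccccc2)c(OCc2ccccc2)c(OCc2ccccc2)c1)c1ccc(OCc2ccccc2)cc1O | intermediate

9 | lithium phenoxide of chalcone 8 | [Li+].[O-]c1cc(OCc2ccccc2)ccc1C(=O)/C=C/c1cc(OCc2ccccc2)c(OCc2ccccc2)c(OCc2ccccc2)c1 | intermediate

10 | 8-bromo-6-lithio-3,5,7,3′,4′,5′-hexa-O-benzylgallocatechin (BGC–Li) | [Li]c1c(OCc4ccccc4)c(Br)c2c(c1OCc4ccccc4)C[C@H](OCc4ccccc4)[C@@H](c3cc(OCc4ccccc4)c(OCc4ccccc4)c(OCc4ccccc4)c3)O2 | intermediate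

11 | BGC–CeCl2, the arylcerium dichloride from 10 | Cl[Ce](Cl)c1c(OCc4ccccc4)c(Br)c2c(c1OCc4ccccc4)C[C@H](OCc4ccccc4)[C@@H](c3cc(OCc4ccccc4)c(OCc4ccccc4)c(OCc4ccccc4)c3)O2 | intermediate

12 | (E)-1-[4-(benzyloxy)-2-hydroxyphenyl]-1-BGC-3-[3,4,5-tris(benzyloxy)phenyl]prop-2-en-1-ol, both carbinol epimers | Oc1cc(OCc5ccccc5)ccc1C(O)(/C=C/c6cc(OCc5ccccc5)c(OCc5ccccc5)c(OCc5ccccc5)c6)c1c(OCc4ccccc4)c(Br)c2c(c1OCc4ccccc4)C[C@H](OCc4ccccc4)[C@@H](c3cc(OCc4ccccc4)c(OCc4ccccc4)c(OCc4ccccc4)c3)O2 | intermediate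

13 | 1-[4-(benzyloxy)-2-hydroxyphenyl]-1-BGC-3-[3,4,5-tris(benzyloxy)phenyl]allyl cation, paired with the chiral phosphoramidate | Oc1cc(OCc5ccccc5)ccc1[C+](/C=C/c6cc(OCc5ccccc5)c(OCc5ccccc5)c(OCc5ccccc5)c6)c1c(OCc4ccccc4)c(Br)c2c(c1OCc4ccccc4)C[C@H](OCc4ccccc4)[C@@H](c3cc(OCc4ccccc4)c(OCc4ccccc4)c(OCc4ccccc4)c3)O2 | intermediate

14 | (2S)-7-(benzyloxy)-4-BGC-2-[3,4,5-tris(benzyloxy)phenyl]-2H-chromene | O(Cc5ccccc5)c1ccc2c(c1)O[C@H](c6cc(OCc5ccccc5)c(OCc5ccccc5)c(OCc5ccccc5)c6)C=C2c1c(OCc4ccccc4)c(Br)c2c(c1OCc4ccccc4)C[C@H](OCc4ccccc4)[C@@H](c3cc(OCc4ccccc4)c(OCc4ccccc4)c(OCc4ccccc4)c3)O2 | intermediate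

15 | C3 alkylborane of 14: BH2 at C3 trans to ring B, H at C4 cis to boron | O(Cc5ccccc5)c1ccc2c(c1)O[C@H](c6cc(OCc5ccccc5)c(OCc5ccccc5)c(OCc5ccccc5)c6)[C@@H](B)[C@@H]2c1c(OCc4ccccc4)c(Br)c2c(c1OCc4ccccc4)C[C@H](OCc4ccccc4)[C@@H](c3cc(OCc4ccccc4)c(OCc4ccccc4)c(OCc4ccccc4)c3)O2 | intermediate

16 | (2R,3S,4S)-7-(benzyloxy)-4-BGC-2-[3,4,5-tris(benzyloxy)phenyl]chroman-3-ol (deca-O-benzyl-8(D)-bromo dimer) | O(Cc5ccccc5)c1ccc2c(c1)O[C@H](c6cc(OCc5ccccc5)c(OCc5ccccc5)c(OCc5ccccc5)c6)[C@@H](O)[C@@H]2c1c(OCc4ccccc4)c(Br)c2c(c1OCc4ccccc4)C[C@H](OCc4ccccc4)[C@@H](c3cc(OCc4ccccc4)c(OCc4ccccc4)c(OCc4ccccc4)c3)O2 | intermediate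

17 | robinetinidol-(4α→6)-gallocatechin, CNP0311915.1 | Oc1ccc2c(c1)O[C@H](c1cc(O)c(O)c(O)c1)[C@@H](O)[C@@H]2c1c(O)cc2c(c1O)C[C@H](O)[C@@H](c1cc(O)c(O)c(O)c1)O2 | target

**Count and risks**

Total step count: 9. Longest linear sequence: 8 steps (steps 1–4 and 6–9); step 5 is a one-step side branch.

Steps most likely to fail:

Step 7. Facial control in the ion pair may be lost, either through an uncatalysed racemic closure of the very easily ionized carbinol or through re-ionization of the product at its C2–O1 bond. The fallback sets out from 12 and comes back at 14; it gives up catalyst control for a resolution with recycling. Closure with an achiral acid (pyridinium p-toluenesulfonate, CH2Cl2, 0 °C) would give 14 together with its C2 epimer, the (2R)-chromene F1. Because of the gallocatechin unit the two are diastereomers and would be separated by preparative HPLC. F1 would then be returned to the same acid, which equilibrates it with 14 through cation 13.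

Step 6. The hindered, chelated aryl nucleophile may fail to reach the phenoxide-deactivated carbonyl, with conjugate addition, protonation of the aryl metal or no reaction as the result. The fallback sets out from 5 and comes back at 12; it sends the large nucleophile to an aldehyde and a small one to the ketone. Aryllithium 10 (from 5 and n-BuLi, 2 equiv) would be added to commercial 4-(benzyloxy)-2-hydroxybenzaldehyde to give the benzhydrol F2, and MnO2 would oxidize it to the 2-hydroxybenzophenone F3. Takai olefination of aldehyde 7 (CrCl2, CHI3, THF) would give the (E)-vinyl iodide F4, and iodine–lithium exchange with t-BuLi the alkenyllithium F5. Addition of F5 (2 equiv, −78 °C) to F3 would give 12.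

Step 8. The crowded C4, which carries ring D with two ortho benzyloxy groups, may refuse the hydrogen transfer from boron; facial selectivity may be poor; or the C3 borane may eliminate toward O1 and open ring C. The fallback sets out from 5 and comes back at 16; it sets C4 first and closes ring C on a chain that already carries the C3 oxygen. Benzhydrol F2 (made from 5 as above) would be ionized to its o-quinone methide in the presence of the diethyl (E)-alkenylboronate F6 (from F5 and B(OEt)3, then HCl in ether) and (S)-3,3′-dibromo-1,1′-bi-2-naphthol (15 mol %), a chiral-biphenol-catalysed alkenylboronate addition that should give the (S)-1,1,3-triarylpropene F7 (sense of induction to be confirmed). Asymmetric dihydroxylation of the E-alkene (OsO4 cat., (DHQ)2PHAL, N-methylmorpholine N-oxide as oxidant so that the phenol is spared) would give the syn-diol F8. Mitsunobu closure (PPh3, diisopropyl azodicarboxylate, THF, 0 °C) with inversion at the benzylic C2 would then form O1–C2 and give 16.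

**Further compounds**

F1 | step 7 | (2R)-7-(benzyloxy)-4-BGC-2-[3,4,5-tris(benzyloxy)phenyl]-2H-chromene | O(Cc5ccccc5)c1ccc2c(c1)O[C@@H](c6cc(OCc5ccccc5)c(OCc5ccccc5)c(OCc5ccccc5)c6)C=C2c1c(OCc4ccccc4)c(Br)c2c(c1OCc4ccccc4)C[C@H](OCc4ccccc4)[C@@H](c3cc(OCc4ccccc4)c(OCc4ccccc4)c(OCc4ccccc4)c3)O2

F2 | step 6 | [4-(benzyloxy)-2-hydroxyphenyl](BGC)methanol, both carbinol epimers | Oc1cc(OCc5ccccc5)ccc1C(O)c1c(OCc4ccccc4)c(Br)c2c(c1OCc4ccccc4)C[C@H](OCc4ccccc4)[C@@H](c3cc(OCc4ccccc4)c(OCc4ccccc4)c(OCc4ccccc4)c3)O2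

F3 | step 6 | [4-(benzyloxy)-2-hydroxyphenyl](BGC)methanone | Oc1cc(OCc5ccccc5)ccc1C(=O)c1c(OCc4ccccc4)c(Br)c2c(c1OCc4ccccc4)C[C@H](OCc4ccccc4)[C@@H](c3cc(OCc4ccccc4)c(OCc4ccccc4)c(OCc4ccccc4)c3)O2

F4 | step 6 | (E)-1,2,3-tris(benzyloxy)-5-(2-iodoethenyl)benzene | I/C=C/c1cc(OCc2ccccc2)c(OCc2ccccc2)c(OCc2ccccc2)c1

F5 | step 6 | (E)-2-[3,4,5-tris(benzyloxy)phenyl]ethenyllithium | [Li]/C=C/c1cc(OCc2ccccc2)c(OCc2ccccc2)c(OCc2ccccc2)c1

F6 | step 8 | diethyl (E)-2-[3,4,5-tris(benzyloxy)phenyl]ethenylboronate | CCOB(OCC)/C=C/c1cc(OCc2ccccc2)c(OCc2ccccc2)c(OCc2ccccc2)c1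

F7 | step 8 | 5-(benzyloxy)-2-{(1S,2E)-1-BGC-3-[3,4,5-tris(benzyloxy)phenyl]prop-2-en-1-yl}phenol | Oc1cc(OCc5ccccc5)ccc1[C@@H](c1c(OCc4ccccc4)c(Br)c2c(c1OCc4ccccc4)C[C@H](OCc4ccccc4)[C@@H](c3cc(OCc4ccccc4)c(OCc4ccccc4)c(OCc4ccccc4)c3)O2)/C=C/c6cc(OCc5ccccc5)c(OCc5ccccc5)c(OCc5ccccc5)c6

F8 | step 8 | (1S,2S,3S)-3-[4-(benzyloxy)-2-hydroxyphenyl]-3-BGC-1-[3,4,5-tris(benzyloxy)phenyl]propane-1,2-diol | Oc1cc(OCc5ccccc5)ccc1[C@@H](c1c(OCc4ccccc4)c(Br)c2c(c1OCc4ccccc4)C[C@H](OCc4ccccc4)[C@@H](c3cc(OCc4ccccc4)c(OCc4ccccc4)c(OCc4ccccc4)c3)O2)[C@H](O)[C@@H](O)c6cc(OCc5ccccc5)c(OCc5ccccc5)c(OCc5ccccc5)c6
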